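The numbers in the tables were computed with made-up constants; noise was put on by code.

1. L is the larger product in the earlier runs: in blue at 90.0 s, L stands at 88.4% and Q at 6.5%. The question is how the split between them moves with time.

| flask | Z | D | remark | time |
|---|---|---|---|---|
| blue | 5 mM | 0.14 mM | run made earlier |  |
| grey | 5 mM | 0.22 mM | run made earlier |  |
| violet | 10 mM | 0.10 mM | run made earlier |  |
| flask | 5.0 mM | 0.100 mM |  | 2.0 min |

- blue (time / s: Q / %, L / %, Z / %): 12.0: 4.1, 57.2, 14.6; 30.0: 5.9, 80.2, 3.1; 60.0: 6.7, 86.4, 0.9; 90.0: 6.5, 88.4, 0.9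
- grey (time / s: Q / %, L / %, Z / %): 25.0: 5.1, 75.6, 4.8; 50.0: 6.1, 83.8, 0.8; 80.0: 6.1, 87.2, 0.4; 90.0: 6.6, 87.2, 0.6
- violet (time / s: Q / %, L / %, Z / %): 12.0: 4.3, 58.7, 15.6; 30.0: 5.5, 81.8, 3.5; 60.0: 7.2, 88.6, 0.6; 90.0: 6.2, 90.0, 1.4

(scatter of a reading: 0.5 percentage points)

1. ratio of Q to L at 1.5 s
2. ratio of Q to L at 15 s
3. ratio of Q to L at 2.0 min
4. which of Q and L there is more of at 2.0 min



2. I define ρ, the late split (a selectivity factor), as the sum of Q over the sum of L in the last readings of the three runs. As a reading, 0.0727.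

3. Blue already gives 0.0717 at 12.0 s, and violet, with twice the Z and less D, gives 0.0733. So, as far as these readings show, the split stands from that time on, and this flask's charges lie inside those tried.

4. But Q, L and Z sum to 75.9% in blue at 12.0 s, so material sits in something unseen. A ratio of amounts can therefore differ before that material has come through. Between its first two readings, blue gives Z a half-life of 8.05 s. The time 15 s is longer, so I use ρ there and at 2.0 min, with L leading. The time 1.5 s is shorter and precedes every reading, so I commit no number there.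

5. The forecast gives 0.073 at 1.5 s (range 0.055 to 0.095), 0.073 at 15 s (0.066 to 0.08) and 0.073 at 2.0 min (0.067 to 0.079), with L leading. It agrees with me at the two later times and differs in giving a value at 1.5 s, noting: “The 1.5 s value is extrapolated and rests on tiny amounts”.

6. The flask gives 0.236 at 1.5 s, 0.0726 at 15 s and 0.0754 at 2.0 min. L leads, with L at 90.3% and Q at 6.81%.

    Z ⇌ J (K = 0.790, k = 0.0280 s⁻¹)
    Z ⇌ E (K = 1.30, k = 0.230 s⁻¹)
    Q ⇌ L (K = 7.30, k = 0.00110 s⁻¹)
    Z + Q → X (k = 0.180 M⁻¹ s⁻¹)
    E → L (k = 0.270 s⁻¹)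
    Z → Q (k = 0.00940 s⁻¹)
    Z + D → G (k = 760 M⁻¹ s⁻¹)

7. So ρ lies close to the flask's ratios at the two later times, while at 1.5 s the flask's ratio is 3.25 times ρ. Taking away the path from Z to E, both ways, raises the ratio at 1.5 s from 0.236 to 1200 and turns the lead: in the scheme L forms from E, which has to build up from Z first, whereas Q forms directly from Z.

8. In a neighbour flask with 2.0 mM of Z and this flask's D, ρ, read from runs at 5 mM and 10 mM of Z, gives 0.0727 at 15 s and 2.0 min, and again no number at 1.5 s. The computed ratios are 0.0726 and 0.0756, with 0.235 at 1.5 s.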